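The flavone is disconnected at two ring A bonds, C8a–O1 and C4a–C4, which cuts it into a 3,5-bis(MOM)benzyne and a ring B arylpropiolic acid. The key step exploits the fact that ring A carries O1 on C8a and the C4 carbonyl on the adjacent C4a, with the C5 oxygen next to C4a: a 3-alkoxyaryne inserts into the acid C–O bond with exactly this orientation and delivers the ortho-hydroxyaryl ynone in one operation. The precursors are an ortho-silylaryl triflate made from phloroglucinol and a MOM-protected 3,5-diprenyl-4-hydroxyphenylpropiolic acid made from 4-iodophenol. Amine-mediated 6-endo closure of ring C and acidic methanolysis of the MOM ethers complete the synthesis.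

Key step: step 7

Assumption: honyucitrin is taken as 3',5'-diprenylapigenin, an achiral molecule, so no stereocentre and no alkene geometry has to be controlled (MOM = methoxymethyl, prenyl = 3-methylbut-2-enyl).

Step 1
Reactants: 1 phloroglucinol (benzene-1,3,5-triol)
Product: 2 3,5-bis(methoxymethoxy)phenol
Conditions: MOMCl (2.0 equiv), i-Pr2NEt, DMF, 0 °C to rt; chromatography
Reagents that add atoms: chloromethyl methyl ether (MOMCl), COCCl
Why: Base-mediated O-alkylation with the chloromethyl ether (acetal-type Williamson etherification) acts statistically on three equivalent hydroxyls, so two equivalents of reagent should make the bis-ether the main product, which chromatography separates from the mono- and tris-ethers.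

Step 2
Reactants: 2 3,5-bis(methoxymethoxy)phenol
Product: 3 2-bromo-3,5-bis(methoxymethoxy)phenol
Conditions: NBS (1.0 equiv), CH2Cl2, −78 °C
Reagents that add atoms: N-bromosuccinimide, O=C1CCC(=O)N1Br
Why: Electrophilic aromatic bromination, in which all free ring positions are activated but the carbon flanked by OH and one OMOM group is less hindered than the one between two OMOM groups and is favoured by hydrogen bonding of the reagent to the phenol, so one equivalent of NBS at low temperature should give the ortho-bromophenol.

Step 3
Reactants: 3 2-bromo-3,5-bis(methoxymethoxy)phenol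
Product: 6 3,5-bis(methoxymethoxy)-2-(trimethylsilyl)phenyl trifluoromethanesulfonate, via aryl trimethylsilyl ether 4 (not isolated), via lithium 2-silylphenolate 5 (not isolated)
Conditions: HMDS, THF, reflux, then evaporate; n-BuLi, THF, −78 °C; Tf2O, −78 °C
Reagents that add atoms: hexamethyldisilazane, C[Si](C)(C)N[Si](C)(C)C; trifluoromethanesulfonic anhydride, O=S(=O)(OS(=O)(=O)C(F)(F)F)C(F)(F)F
Why: O-Silylation followed by bromine–lithium exchange sets off a retro-Brook 1,3-shift of silicon from oxygen to the lithiated ortho carbon, and the lithium phenolate so formed is O-sulfonylated by the anhydride, the standard one-flask route to ortho-silylaryl triflates.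

Step 4
Reactants: 7 4-iodophenol; 8 prenyl bromide (1-bromo-3-methylbut-2-ene)
Product: 9 4-iodo-2,6-bis(3-methylbut-2-enyl)phenol
Conditions: NaH (2.2 equiv), toluene, 0 °C to rt; 8 (2.2 equiv)
Reagents that add atoms: none
Why: ortho-C-Alkylation of a sodium phenoxide by SN2 displacement of the allylic bromide in a non-polar solvent, where the tightly aggregated oxygen is shielded and the blocked para position leaves only the two ortho carbons, a reaction established for para-halophenols.

Step 5
Reactants: 9 4-iodo-2,6-bis(3-methylbut-2-enyl)phenol
Product: 10 5-iodo-2-(methoxymethoxy)-1,3-bis(3-methylbut-2-enyl)benzene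
Conditions: NaH, MOMCl, THF/DMF, 0 °C to rt
Reagents that add atoms: chloromethyl methyl ether (MOMCl), COCCl
Why: Williamson-type O-alkylation, in which the small and very reactive chloromethyl ether still reaches the doubly ortho-substituted sodium phenoxide in a dipolar medium.

Step 6
Reactants: 10 5-iodo-2-(methoxymethoxy)-1,3-bis(3-methylbut-2-enyl)benzene; 11 propiolic acid (prop-2-ynoic acid)
Product: 12 3-[4-(methoxymethoxy)-3,5-bis(3-methylbut-2-enyl)phenyl]prop-2-ynoic acid
Conditions: Pd(PPh3)4 (cat.), DBU (2.4 equiv), DMSO, 30 °C; cold aq. citric acid work-up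
Reagents that add atoms: none
Why: Copper-free Sonogashira-type coupling at the terminal C–H of propiolic acid, a known route from aryl iodides to arylpropiolic acids, in which oxidative addition of the iodide to zerovalent palladium proceeds near room temperature, well below the temperature at which the product loses CO2.

Step 7
Reactants: 6 3,5-bis(methoxymethoxy)-2-(trimethylsilyl)phenyl trifluoromethanesulfonate (1.2 equiv); 12 3-[4-(methoxymethoxy)-3,5-bis(3-methylbut-2-enyl)phenyl]prop-2-ynoic acid
Product: 14 1-[2-hydroxy-4,6-bis(methoxymethoxy)phenyl]-3-[4-(methoxymethoxy)-3,5-bis(3-methylbut-2-enyl)phenyl]prop-2-yn-1-one, via 3,5-bis(methoxymethoxy)benzyne 13 (not isolated)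
Conditions: CsF (3 equiv), THF, sealed tube, 90 °C; aq. NH4Cl quench at 0 °C once 12 is consumed
Reagents that add atoms: none
Why: Fluoride attacks silicon in 6 and the resulting aryl anion expels triflate to give aryne 13; the carboxylate of 12 then adds through oxygen to the aryne carbon remote from the flanking OMOM group, which places the negative charge on the carbon ortho to that group. This aryl anion attacks the neighbouring ester carbonyl through a four-membered alkoxide that opens by C–O cleavage to the ortho-acyl phenoxide, so C8a–O1 and C4a–C4 are formed in one operation (an anionic Fries-type 1,3-acyl shift). The closest known reaction is the fluoride-mediated insertion of arynes into the C–O bond of carboxylic acids to give ortho-hydroxyaryl ketones, which also accepts arylpropiolic acids. No ring is closed and no stereocentre is created. The regiochemistry needed, oxygen at C8a and acyl at C4a beside the C5 oxygen, is secured by the 3-alkoxyaryne itself, since the inductively withdrawing OMOM group stabilises the developing ortho anion and shields its own side from the nucleophile. Acyl transfer must also outrun protonation of the aryl anion and ring closure of the product phenoxide, which is why an aprotic ether solvent, dry CsF, a moderate temperature and an early buffered quench are chosen.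

Step 8
Reactants: 14 1-[2-hydroxy-4,6-bis(methoxymethoxy)phenyl]-3-[4-(methoxymethoxy)-3,5-bis(3-methylbut-2-enyl)phenyl]prop-2-yn-1-one
Product: 16 5,7-bis(methoxymethoxy)-2-[4-(methoxymethoxy)-3,5-bis(3-methylbut-2-enyl)phenyl]-4H-chromen-4-one, via diethylamino enone 15 (not isolated)
Conditions: Et2NH (5 equiv), EtOH, 60 °C
Reagents that add atoms: none
Why: Aza-Michael addition of diethylamine to the ynone gives the β-amino enone, and the neighbouring phenol then replaces the amine by intramolecular oxa-Michael addition–elimination at C2, a pathway that can only give the six-membered pyranone (overall 6-endo) and shuts out 5-exo closure to the aurone.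

Step 9
Reactants: 16 5,7-bis(methoxymethoxy)-2-[4-(methoxymethoxy)-3,5-bis(3-methylbut-2-enyl)phenyl]-4H-chromen-4-one
Product: 17 honyucitrin, 5,7-dihydroxy-2-[4-hydroxy-3,5-bis(3-methylbut-2-enyl)phenyl]-4H-chromen-4-one
Conditions: aq. HCl (about 1 M overall), MeOH/THF, 40 °C
Reagents that add atoms: none
Why: Acid-catalysed acetal exchange with methanol cleaves all three MOM ethers, and at this acidity and temperature protonation of the trisubstituted prenyl alkenes, the entry to chroman formation with the adjacent phenol, should remain slower than acetal cleavage.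

Compound list
1 | phloroglucinol (benzene-1,3,5-triol) | Oc1cc(O)cc(O)c1 | starting material
2 | 3,5-bis(methoxymethoxy)phenol | COCOc1cc(O)cc(OCOC)c1 | intermediate
3 | 2-bromo-3,5-bis(methoxymethoxy)phenol | COCOc1cc(O)c(Br)c(OCOC)c1 | intermediate
4 | [2-bromo-3,5-bis(methoxymethoxy)phenoxy]trimethylsilane | COCOc1cc(O[Si](C)(C)C)c(Br)c(OCOC)c1 | intermediate
5 | lithium 3,5-bis(methoxymethoxy)-2-(trimethylsilyl)phenolate | [Li+].[O-]c1cc(OCOC)cc(OCOC)c1[Si](C)(C)C | intermediate
6 | 3,5-bis(methoxymethoxy)-2-(trimethylsilyl)phenyl trifluoromethanesulfonate | COCOc1cc(OCOC)c([Si](C)(C)C)c(OS(=O)(=O)C(F)(F)F)c1 | intermediate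
7 | 4-iodophenol | Oc1ccc(I)cc1 | starting material
8 | prenyl bromide (1-bromo-3-methylbut-2-ene) | CC(C)=CCBr | starting material
9 | 4-iodo-2,6-bis(3-methylbut-2-enyl)phenol | CC(C)=CCc1cc(I)cc(CC=C(C)C)c1O | intermediate
10 | 5-iodo-2-(methoxymethoxy)-1,3-bis(3-methylbut-2-enyl)benzene | COCOc1c(CC=C(C)C)cc(I)cc1CC=C(C)C | intermediate
11 | propiolic acid (prop-2-ynoic acid) | C#CC(=O)O | starting material
12 | 3-[4-(methoxymethoxy)-3,5-bis(3-methylbut-2-enyl)phenyl]prop-2-ynoic acid | OC(=O)C#Cc1cc(CC=C(C)C)c(OCOC)c(CC=C(C)C)c1 | intermediate
13 | 3,5-bis(methoxymethoxy)benzyne (1,2-didehydro-3,5-bis(methoxymethoxy)benzene) | COCOC1=CC(OCOC)=CC#C1 | intermediate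
14 | 1-[2-hydroxy-4,6-bis(methoxymethoxy)phenyl]-3-[4-(methoxymethoxy)-3,5-bis(3-methylbut-2-enyl)phenyl]prop-2-yn-1-one | COCOc1cc(O)c(C(=O)C#Cc2cc(CC=C(C)C)c(OCOC)c(CC=C(C)C)c2)c(OCOC)c1 | intermediate
15 | 3-(diethylamino)-1-[2-hydroxy-4,6-bis(methoxymethoxy)phenyl]-3-[4-(methoxymethoxy)-3,5-bis(3-methylbut-2-enyl)phenyl]prop-2-en-1-one (alkene geometry not defined; either isomer closes) | CCN(CC)C(=CC(=O)c1c(O)cc(OCOC)cc1OCOC)c1cc(CC=C(C)C)c(OCOC)c(CC=C(C)C)c1 | intermediate
16 | 5,7-bis(methoxymethoxy)-2-[4-(methoxymethoxy)-3,5-bis(3-methylbut-2-enyl)phenyl]-4H-chromen-4-one | COCOc1cc(OCOC)c2c(c1)oc(-c1cc(CC=C(C)C)c(OCOC)c(CC=C(C)C)c1)cc2=O | intermediate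
17 | honyucitrin, 5,7-dihydroxy-2-[4-hydroxy-3,5-bis(3-methylbut-2-enyl)phenyl]-4H-chromen-4-one | CC(C)=CCc1cc(-c2cc(=O)c3c(O)cc(O)cc3o2)cc(CC=C(C)C)c1O | target

Total step count: 9. Longest linear sequence: 6 steps (steps 1, 2, 3, 7, 8, 9, or equally steps 4, 5, 6, 7, 8, 9).

Steps most likely to fail

Step 7. Several processes could divert the reaction: protonation of the aryl anion before the acyl group has shifted (leaving plain O-arylation), addition of the carboxylate in the opposite orientation, consumption of the aryne by an ene reaction at a prenyl group, or closure of the product phenoxide in the flask in the 5-exo mode. Early 6-endo closure would do no harm, since it gives 16, the product of step 8. The fallback sets out from bromophenol 3 and acid 12 and comes back at ynone 14. Esterification (DCC, cat. DMAP, CH2Cl2, 0 °C) should give 2-bromo-3,5-bis(methoxymethoxy)phenyl 3-[4-(methoxymethoxy)-3,5-bis(3-methylbut-2-enyl)phenyl]prop-2-ynoate F1. Bromine–lithium exchange (t-BuLi, 2 equiv, THF/Et2O, −100 °C) then generates the same ortho-acyloxy aryl anion, now at a position fixed by the bromine and with no aryne involved. Its 1,3-acyl shift from oxygen to carbon (halogen–metal-exchange-induced anionic Fries rearrangement) should give 14 after an NH4Cl quench.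

Step 6. The coupled acid could lose CO2 at palladium, which would lead on to the terminal alkyne and to a second arylation, or oxidative addition to the electron-rich iodide could stall at the low temperature that protects the acid. The fallback sets out from iodide 10 and comes back at acid 12. Sonogashira coupling with trimethylsilylacetylene (PdCl2(PPh3)2, CuI, Et3N, rt) should give trimethyl{[4-(methoxymethoxy)-3,5-bis(3-methylbut-2-enyl)phenyl]ethynyl}silane F2. K2CO3 (cat.) in MeOH should then give 5-ethynyl-2-(methoxymethoxy)-1,3-bis(3-methylbut-2-enyl)benzene F3. Deprotonation with n-BuLi (THF, −78 °C), trapping with CO2 and brief acidification with cold dilute HCl should give 12. The carboxyl carbon then comes from CO2 and the acid never meets palladium.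

Step 2. Bromination could occur at the carbon para to the hydroxyl (between the two OMOM groups) or proceed twice, which would put silicon and triflate in the wrong relationship. The fallback sets out from phenol 2 and comes back at lithium phenolate 5, so that silicon is placed by directed metalation instead of through a bromide. Carbamoylation (Et2NCOCl, NaH, THF) should give 3,5-bis(methoxymethoxy)phenyl N,N-diethylcarbamate F4. Directed ortho-metalation (s-BuLi, TMEDA, THF, −78 °C) should occur at the carbon between the carbamate and an OMOM group, where both directors cooperate and the carbamate is the stronger one, and a TMSCl quench should give 3,5-bis(methoxymethoxy)-2-(trimethylsilyl)phenyl N,N-diethylcarbamate F5. Reductive cleavage of the carbamate (LiAlH4, THF, reflux) should give 3,5-bis(methoxymethoxy)-2-(trimethylsilyl)phenol F6. n-BuLi (THF, −78 °C) converts this phenol into 5, which is triflated with Tf2O as in step 3.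

Further compounds
F1 | step 7 | 2-bromo-3,5-bis(methoxymethoxy)phenyl 3-[4-(methoxymethoxy)-3,5-bis(3-methylbut-2-enyl)phenyl]prop-2-ynoate | COCOc1cc(OC(=O)C#Cc2cc(CC=C(C)C)c(OCOC)c(CC=C(C)C)c2)c(Br)c(OCOC)c1
F2 | step 6 | trimethyl{[4-(methoxymethoxy)-3,5-bis(3-methylbut-2-enyl)phenyl]ethynyl}silane | C[Si](C)(C)C#Cc1cc(CC=C(C)C)c(OCOC)c(CC=C(C)C)c1
F3 | step 6 | 5-ethynyl-2-(methoxymethoxy)-1,3-bis(3-methylbut-2-enyl)benzene | C#Cc1cc(CC=C(C)C)c(OCOC)c(CC=C(C)C)c1
F4 | step 2 | 3,5-bis(methoxymethoxy)phenyl N,N-diethylcarbamate | CCN(CC)C(=O)Oc1cc(OCOC)cc(OCOC)c1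
F5 | step 2 | 3,5-bis(methoxymethoxy)-2-(trimethylsilyl)phenyl N,N-diethylcarbamate | CCN(CC)C(=O)Oc1cc(OCOC)cc(OCOC)c1[Si](C)(C)C
F6 | step 2 | 3,5-bis(methoxymethoxy)-2-(trimethylsilyl)phenol | COCOc1cc(O)c([Si](C)(C)C)c(OCOC)c1
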